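Daucane numbering is used throughout. Ring A (five-membered) is C1–C2–C3–C4–C5 and ring B (seven-membered) is C1–C5–C6–C7–C8–C9–C10. C15 is the methyl group on C1, C14 the methylene carbon on C8, and C11–C13 the isopropyl group on C4. The face of the bicycle that carries C15 is called β.

## Analysis of the target

The target is a daucane (carotane) sesquiterpenoid ester: cyclopentane ring A is trans-fused through the C1–C5 bond to cycloheptane ring B, and O6 is acylated by 4-hydroxybenzoic acid. It has five stereocentres: the quaternary C1 with the angular methyl C15, the tertiary carbinol C4 with the isopropyl group, the ring-fusion methine C5, the ester-bearing C6 and the allylic carbinol C9. C15, the 4-hydroxyl and the 9-hydroxyl lie on the β face, while H5 and the ester oxygen lie on the α face, which corresponds to 1R,4R,5S,6S,9R. C1, C5, C4 and C6 form one contiguous block at the ring fusion, whereas C9 sits alone across ring B next to the exocyclic C8=C14 methylene group. The sensitive groups are the tertiary alcohol (dehydration, or attack across the ring on an electrophilic C8), the 1,1-disubstituted alkene with its allylic alcohol (the corresponding ketone is a reactive α-methylene ketone) and the aryl ester with its free phenol. The difficulty is a trans-hydroazulene with a quaternary centre at the fusion and a tertiary alcohol cis to the angular methyl group, that is, on the face a reagent avoids, combined with three oxygen functions of which the one at C6 has no neighbouring group to guide a reagent. The strategy rests on the fact that the fifteen skeletal carbons form an intact farnesyl chain: only the bonds C1–C10 and C4–C5 are not bonds of that chain, and C8, C9 and C14 correspond to its terminal allylic alkene. Both rings can therefore be closed in one cationic bicyclisation of an acyclic C15 diphosphate, which leaves a C8=C9 alkene from which the C8=C14/C9–OH unit is made.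

## Retrosynthetic reasoning

**Phenol protecting group.** The last bond cut is the O–Si bond: 14 is 13 without the triisopropylsilyl group on the phenol. The phenol is masked because a free ArOH would consume the aluminium amide base and would let the hydroxy acid acylate itself. A silyl ether is chosen because a fluoride source removes it at the end without touching the ester or either alcohol.

**C9–H bond.** The allylic carbinol C9 of 13 is traced to the α-methylene ketone 12, and 12 to the C9 epimer 11. The reason is that the oxygen reaches C9 by way of an epoxide that should form on the α face, whereas the target needs O9 on the β face. An oxidation–reduction pair turns the centre over, and because the ketone erases C9, both epoxide epimers converge on 12. The forward reduction has to add hydride 1,2 and from the α face.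

**C8=C14 and C9–O.** The allylic alcohol 11 is traced to epoxide 10 by returning a proton to C14 and re-forming the C8–O bond, and 10 to the trisubstituted alkene 9 by removing the epoxide oxygen. The cut is made here because a C8=C9 alkene carrying C14 as a methyl group is exactly what the cyclisation of the farnesyl chain leaves behind. The forward isomerisation must take the proton from C14 and not from C7.

**Ester C–O bond.** Compound 9 is cut at the acyl–O6 bond into diol 5 and the protected acid 8. The ester is introduced before the alkene chemistry so that the only secondary alcohol present at that stage is O6, and no choice between O6 and O9 arises. Acid 8 comes from 6 by silylation through the silyl ester 7.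

**C6–O bond.** Diol 5 is traced to alcohol 4 by replacing the 6α-hydroxyl with hydrogen. C6 is a plain ring methylene flanked by C5 and C7, with no functional group from which chemical oxidation could be directed, so the forward step is an enzymatic C–H hydroxylation that has to find the pro-α hydrogen of C6.

**Both rings.** Alcohol 4 is cut at C1–C10 and C4–C5, and the hydroxyl group is removed from C4, which unfolds the bicycle to the acyclic diphosphate 3. No other pair of cuts returns an unbranched, commercially available C15 chain with every carbon in place. The forward reaction has to close ring B and ring A, set C1, C5 and C4, and stop at the C4 cation by hydration.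

**Diphosphate.** Compound 3 is traced through the allylic chloride 2 to farnesol 1 by two routine functional-group changes at the primary allylic carbon, so that all risk is carried by the cyclisation.

## Alternatives that were turned down

**Alternative 1:** Ring B is traced back to a six-membered ring by taking out C8: the bonds C7–C8 and C8–C9 are cut and C7 is joined to C9. This leads to the trans-hydrindane silyl enol ether A1, which already carries O4, O6 and the stereocentres C1, C4, C5 and C6. In the forward direction dichlorocarbene, made from CHCl3 and KOt-Bu, adds to the C7=C9 enol ether bond of A1, and the siloxydichlorocyclopropane opens with loss of chloride to the 8-chloro-7-en-9-one A2.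

- For it: every step is of a well-tried type, the enol ether fixes where the carbon is inserted, the C9 oxygen arrives together with the new carbon, and no stereocentre is formed in the key step.
- Against it: A1 is itself a densely substituted bicycle whose four stereocentres need a long separate sequence. C8 arrives bearing chlorine and not the carbon C14, so dechlorination, saturation of C7=C8 and an α-methylenation must follow. The strongly basic carbene conditions also meet an allylic ether at C6.
- Comparison: Alternative 1 is stronger than the chosen route in precedent and in predictability of configuration. It is much weaker in step economy, because its key step adds a single carbon, whereas the cyclisation of 3 forms both rings, two skeletal bonds and three stereocentres at once. Its reliability is the reason it serves as the chemical fallback for step 3.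

**Alternative 2:** Ring A is opened at C4–C5 and the methyl group C15 is taken off C1, which gives the achiral cycloheptenone A3 with an isopropyl ketone side chain on C1 and a ketal at C9. In the forward direction Cu(OTf)2 with a chiral phosphoramidite transfers methyl from Me3Al to C1 of A3, and the aluminium enolate at C5 adds to the side-chain ketone to give ketol A4.

- For it: asymmetric catalysis on an achiral substrate gives two bonds, ring A and three stereocentres in one flask. Oxygen at C6 and C9 is part of the design; on this point it is stronger than the chosen route, which has to bring in O6 by C–H hydroxylation.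
- Against it: the tether from C1 can deliver C4 only to the face of the enolate carbon C5 on which C2 lies. The kinetic closure should therefore give the cis-fused bicycle (H5 cis to C15), with C4 and C5 both opposite to what the target needs relative to C1. The trans-fused A4 could then arise only by retro-aldol equilibration, whose outcome is open and which competes with dehydration of the tertiary ketol. In addition, Me3Al meets two ketones, A3 needs several steps of its own, and C14 is missing and must be added later at C8.
- Comparison: it is shorter than Alternative 1 and needs no biocatalyst development, so it is stronger than the chosen route in availability of the catalyst. It is weaker where the target is hardest, the relative configuration of C1, C4 and C5, which the chosen route hands to an enzyme pocket.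

**Alternative 3:** Both rings are traced to an arene. C1–C5 and C1–C10 are cut, ring B becomes a benzene ring (C5–C10), and C1 becomes the carbene carbon of the α-methyl diazoketone A5, in which the C4 carbinol links the arene to the diazoketone chain. In the forward direction the copper carbenoid from A5 (Cu(MeCN)4PF6, chiral bis(oxazoline)) adds across the arene bond C5–C10, and the norcaradiene opens to the cycloheptatriene A6 (Buchner reaction), which closes ring A and enlarges the arene to ring B.

- For it: both rings and the quaternary C1 form in one step from a flat, easily assembled arene. C14 and the oxygens at C6 and C9 are carried in as arene substituents; on this point it is stronger than the chosen route, which has none of the three after its key step.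
- Against it: the carbenoid bears a methyl group and is prone to a 1,2-hydride shift to the enone. It must choose the C5–C10 bond over the methoxy-bearing C5–C6 bond, and the right face against the existing C4 centre. A6 is also at the wrong oxidation level almost everywhere: the C2 ketone must be removed, two enol ethers hydrolysed, and three ring-B double bonds reduced with control of C5 and C6 before the C8 methylene group can be re-formed.
- Comparison: the sequence after the key step is far longer, and the configuration of C5 is deferred to a reduction. The chosen route delivers ring A at the final oxidation level with C1, C4 and C5 set in the ring-forming step.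

Key step: step 3

Remark on the chemistry: the cyclase of step 3 and the hydroxylase of step 4 are taken to be enzyme variants that first have to be obtained by screening and directed evolution.

## Route

Step 1
Reactants: 1 (2E,6E)-farnesol
Product: 2 (2E,6E)-farnesyl chloride
Conditions: NCS, Me2S, CH2Cl2, −40 → 0 °C
Reagents that add atoms: N-chlorosuccinimide, O=C1CCC(=O)N1Cl
Why: Corey–Kim-type chlorination: the alkoxysulfonium salt of the primary allylic alcohol is displaced by chloride in an SN2 reaction at the unhindered carbon, so neither allylic transposition nor loss of the (2E) geometry is expected; no stereocentre is formed.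

Step 2
Reactants: 2 (2E,6E)-farnesyl chloride
Product: 3 (2E,6E)-farnesyl diphosphate (handled as its ammonium salt)
Conditions: (Bu4N)3HP2O7, MeCN, 25 °C; then cation-exchange resin (NH4+ form), cellulose chromatography
Reagents that add atoms: tris(tetrabutylammonium) hydrogen diphosphate, CCCC[N+](CCCC)(CCCC)CCCC.CCCC[N+](CCCC)(CCCC)CCCC.CCCC[N+](CCCC)(CCCC)CCCC.OP(=O)([O-])OP(=O)([O-])[O-]
Why: SN2 displacement of the primary allylic chloride by the diphosphate anion in a dipolar aprotic solvent; the bulky, weakly basic nucleophile attacks only the primary carbon, the alkene geometries stay as they are, and cation exchange gives the water-soluble salt that the enzyme accepts.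

Step 3
Reactants: 3 (2E,6E)-farnesyl diphosphate
Product: 4 (1R,4R,5R)-dauc-8-en-4-ol (dauc-8-en-4β-ol)
Conditions: evolved daucane-type class 1 sesquiterpene cyclase, MgCl2, HEPES–NaOH buffer pH 7.5, dithiothreitol, 30 °C, pentane overlay
Reagents that add atoms: water, O
Why: Proposed new method: no known cyclase releases 4, so the step depends on a variant to be evolved from a carotol-type daucane synthase; the closest known reaction type is the magnesium-dependent cyclisation of 3 by class 1 sesquiterpene synthases to bicyclic tertiary alcohols with capture of water, as in the biosynthesis of carotol. Ionisation of 3, return of the diphosphate to the tertiary allylic carbon within the active site and renewed ionisation from the cisoid conformer give an allyl cation that ends at C10 (daucane numbering, the former CH2O carbon) with a cis C8=C9 bond. The C1=C5 alkene attacks C10 through C1 and closes ring B as a seven-membered ring with both alkene carbons inside the new ring (endo mode), while the distal C4=C11 alkene adds through C4 to the charge developing at C5 and closes ring A in a 5-exo mode, so that no free secondary cation is needed and the charge ends on C11. A 1,2-hydride shift from C4 to C11 makes the isopropyl group and a tertiary cation at C4, which a bound water molecule captures. C1 and C5 are set together by anti addition of C10 and C4 across the (E)-configured C1=C5 alkene, which can only give the trans ring fusion, and their absolute sense is fixed by the fold that the chiral pocket imposes on the chain. C4 is set by the face of water attack, which is decided by the position of the water in the pocket and not by the substrate; it has to be the β face, cis to C15. The selectivity needed is termination at the C4 cation, that is, water capture faster than a second hydride shift from C5 (the carotol pathway) and faster than proton loss to dienes; the substrate secures only the trans relation of C1 and C5 through its (E)-alkene, and everything else is asked of the evolved active site.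

Step 4
Reactants: 4 (1R,4R,5R)-dauc-8-en-4-ol
Product: 5 (1R,4R,5S,6S)-dauc-8-ene-4,6-diol (the 4β,6α-diol jaeschkeanadiol)
Conditions: cytochrome P450 monooxygenase variant (CYP102A1 lineage, selected by screening), NADP+ (cat.), D-glucose, glucose dehydrogenase, air, K2HPO4/KH2PO4 buffer pH 8.0, 25 °C
Reagents that add atoms: dioxygen, O=O
Why: Cytochrome P450 hydroxylation of a non-activated ring methylene (hydrogen abstraction by the oxo-iron species of the haem, then oxygen rebound with retention) is an established reaction type for sesquiterpenoids; the variant must bind 4 so that the pro-α hydrogen of C6 faces the iron, which sets C6 as S (6α-OH) under enzyme control, and must keep the allylic C7, C10 and C14 hydrogens and the alkene away from it.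

Step 5
Reactants: 6 4-hydroxybenzoic acid
Product: 8 4-(triisopropylsilyloxy)benzoic acid, via silyl ester 7 (not isolated)
Conditions: TIPSCl, imidazole, DMF, 25 °C; then AcOH/THF/H2O, 25 °C
Reagents that add atoms: triisopropylsilyl chloride, CC(C)[Si](Cl)(C(C)C)C(C)C
Why: Silylation of both the phenol and the carboxylic acid, then selective hydrolysis of the far more labile silyl ester 7 by mild aqueous acid, which leaves the aryl silyl ether; the triisopropylsilyl group is chosen because it survives carbodiimide coupling, peracid, the aluminium amide, oxidation and borohydride and leaves with fluoride.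

Step 6
Reactants: 5 (1R,4R,5S,6S)-dauc-8-ene-4,6-diol; 8 4-(triisopropylsilyloxy)benzoic acid
Product: 9 (1R,4R,5S,6S)-4-hydroxydauc-8-en-6-yl 4-(triisopropylsilyloxy)benzoate
Conditions: EDC·HCl, DMAP, CH2Cl2, 0 → 25 °C
Reagents that add atoms: none
Why: Steglich esterification (carbodiimide activation, acyl transfer by DMAP): the equatorial secondary 6α-hydroxyl is acylated, whereas the tertiary 4β-hydroxyl, flanked by the isopropyl group and the ring fusion, does not react; no stereocentre is touched.

Step 7
Reactants: 9 (1R,4R,5S,6S)-4-hydroxydauc-8-en-6-yl 4-(triisopropylsilyloxy)benzoate
Product: 10 (1R,4R,5S,6S,8R,9S)-8,9-epoxy-4-hydroxydaucan-6-yl 4-(triisopropylsilyloxy)benzoate (the 8α,9α-epoxide)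
Conditions: mCPBA, NaHCO3, CH2Cl2, 0 °C
Reagents that add atoms: 3-chloroperoxybenzoic acid, OOC(=O)c1cccc(Cl)c1
Why: Prilezhaev epoxidation of the only alkene; the peracid should approach the α face, away from the axial C15 methyl group on the homoallylic C1, which sets C8 and C9 as 8R,9S, and the buffer prevents acid-promoted attack of the 4β-hydroxyl on C8; because C9 is later oxidised to the ketone, any β-epoxide that forms converges on the same enone 12.

Step 8
Reactants: 10 (1R,4R,5S,6S,8R,9S)-8,9-epoxy-4-hydroxydaucan-6-yl 4-(triisopropylsilyloxy)benzoate
Product: 11 (1R,4R,5S,6S,9S)-4,9-dihydroxydauc-8(14)-en-6-yl 4-(triisopropylsilyloxy)benzoate (the 9α-alcohol)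
Conditions: Et2AlCl, LiTMP (excess), toluene, 0 °C; then aq. KNaC4H4O6
Reagents that add atoms: none
Why: Base-induced isomerisation of an epoxide to an allylic alcohol by diethylaluminium 2,2,6,6-tetramethylpiperidide (syn β-elimination within the aluminium–epoxide complex): the tertiary C8–O bond breaks and the proton is taken from the methyl group C14, which lies cis to H9 and is the least hindered β-position, so the exocyclic C8=C14 alkene forms while the untouched C9–O bond keeps O9 on the α face (9S); excess reagent covers the free tertiary alcohol, and the hindered amide should not attack the ester.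

Step 9
Reactants: 11 (1R,4R,5S,6S,9S)-4,9-dihydroxydauc-8(14)-en-6-yl 4-(triisopropylsilyloxy)benzoate
Product: 12 (1R,4R,5S,6S)-4-hydroxy-9-oxodauc-8(14)-en-6-yl 4-(triisopropylsilyloxy)benzoate
Conditions: Dess–Martin periodinane, NaHCO3, CH2Cl2, 0 → 25 °C
Reagents that add atoms: none
Why: Dess–Martin oxidation of the secondary allylic alcohol under buffered, non-acidic conditions; the tertiary alcohol cannot be oxidised, and the α-methylene ketone 12 is reduced at once and not stored, because it can isomerise into the ring or add nucleophiles.

Step 10
Reactants: 12 (1R,4R,5S,6S)-4-hydroxy-9-oxodauc-8(14)-en-6-yl 4-(triisopropylsilyloxy)benzoate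
Product: 13 (1R,4R,5S,6S,9R)-4,9-dihydroxydauc-8(14)-en-6-yl 4-(triisopropylsilyloxy)benzoate (the 9β-alcohol)
Conditions: NaBH4, CeCl3·7H2O, MeOH, −78 °C
Reagents that add atoms: none
Why: Luche reduction: the cerium-modified borohydride adds 1,2 to the enone, and hydride should come from the α face, because axial approach on the β face is blocked by the syn-axial C15 methyl group on C1, so that the hydroxyl group ends on the β face (9R); the aryl ester and the aryl silyl ether are inert at −78 °C.

Step 11
Reactants: 13 (1R,4R,5S,6S,9R)-4,9-dihydroxydauc-8(14)-en-6-yl 4-(triisopropylsilyloxy)benzoate
Product: 14 (1R,4R,5S,6S,9R)-4,9-dihydroxydauc-8(14)-en-6-yl 4-hydroxybenzoate (target CNP0164257.2)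
Conditions: Bu4NF, AcOH, THF, 0 °C
Reagents that add atoms: none
Why: Fluoride cleavage of the aryl silyl ether, buffered with acetic acid so that the phenoxide is protonated at once and neither the ester nor the allylic alcohol meets a strong base; no stereocentre is affected.

## Compound list

1 | (2E,6E)-farnesol | CC(C)=CCC/C(C)=C/CC/C(C)=C/CO | starting material
2 | (2E,6E)-farnesyl chloride | CC(C)=CCC/C(C)=C/CC/C(C)=C/CCl | intermediate
3 | (2E,6E)-farnesyl diphosphate (drawn as the acid, handled as the ammonium salt) | CC(C)=CCC/C(C)=C/CC/C(C)=C/COP(=O)(O)OP(=O)(O)O | intermediate
4 | (1R,4R,5R)-dauc-8-en-4-ol (dauc-8-en-4β-ol; (3R,3aR,8aR)-6,8a-dimethyl-3-(propan-2-yl)-1,2,3,3a,4,5,8,8a-octahydroazulen-3-ol) | CC=1CC[C@@H]2[C@](C)(CC[C@@]2(O)C(C)C)CC=1 | intermediate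
5 | (1R,4R,5S,6S)-dauc-8-ene-4,6-diol (4β,6α-diol, jaeschkeanadiol) | CC=1C[C@H](O)[C@@H]2[C@](C)(CC[C@@]2(O)C(C)C)CC=1 | intermediate
6 | 4-hydroxybenzoic acid | OC(=O)c1ccc(O)cc1 | starting material
7 | triisopropylsilyl 4-(triisopropylsilyloxy)benzoate | CC(C)[Si](C(C)C)(C(C)C)OC(=O)c1ccc(O[Si](C(C)C)(C(C)C)C(C)C)cc1 | intermediate (not isolated)
8 | 4-(triisopropylsilyloxy)benzoic acid | CC(C)[Si](C(C)C)(C(C)C)Oc1ccc(C(=O)O)cc1 | intermediate
9 | (1R,4R,5S,6S)-4-hydroxydauc-8-en-6-yl 4-(triisopropylsilyloxy)benzoate | CC=1C[C@H](OC(=O)c3ccc(O[Si](C(C)C)(C(C)C)C(C)C)cc3)[C@@H]2[C@](C)(CC[C@@]2(O)C(C)C)CC=1 | intermediate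
10 | (1R,4R,5S,6S,8R,9S)-8,9-epoxy-4-hydroxydaucan-6-yl 4-(triisopropylsilyloxy)benzoate (8α,9α-epoxide) | C[C@@]12C[C@H](OC(=O)c4ccc(O[Si](C(C)C)(C(C)C)C(C)C)cc4)[C@@H]3[C@](C)(CC[C@@]3(O)C(C)C)C[C@@H]1O2 | intermediate
11 | (1R,4R,5S,6S,9S)-4,9-dihydroxydauc-8(14)-en-6-yl 4-(triisopropylsilyloxy)benzoate (9α-alcohol) | C=C1C[C@H](OC(=O)c3ccc(O[Si](C(C)C)(C(C)C)C(C)C)cc3)[C@@H]2[C@](C)(CC[C@@]2(O)C(C)C)C[C@@H]1O | intermediate
12 | (1R,4R,5S,6S)-4-hydroxy-9-oxodauc-8(14)-en-6-yl 4-(triisopropylsilyloxy)benzoate | C=C1C[C@H](OC(=O)c3ccc(O[Si](C(C)C)(C(C)C)C(C)C)cc3)[C@@H]2[C@](C)(CC[C@@]2(O)C(C)C)CC1=O | intermediate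
13 | (1R,4R,5S,6S,9R)-4,9-dihydroxydauc-8(14)-en-6-yl 4-(triisopropylsilyloxy)benzoate (9β-alcohol) | C=C1C[C@H](OC(=O)c3ccc(O[Si](C(C)C)(C(C)C)C(C)C)cc3)[C@@H]2[C@](C)(CC[C@@]2(O)C(C)C)C[C@H]1O | intermediate
14 | (1R,4R,5S,6S,9R)-4,9-dihydroxydauc-8(14)-en-6-yl 4-hydroxybenzoate ((3R,3aS,4S,7R,8aR)-3,7-dihydroxy-8a-methyl-6-methylidene-3-(propan-2-yl)decahydroazulen-4-yl 4-hydroxybenzoate) | C=C1C[C@H](OC(=O)c2ccc(O)cc2)[C@@H]2[C@](C)(CC[C@@]2(O)C(C)C)C[C@H]1O | target

## Step count and least certain steps

Total step count: 11. Longest linear sequence: 10 steps (1 to 14 by steps 1–4 and 6–11); step 5 is a one-step branch.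

**Step 3 (key step).** What may go wrong: the evolved enzyme fails to terminate at the C4 cation. A second hydride shift followed by hydration at C5, proton loss to dienes, or water attack from the α face may dominate, and no variant with useful selectivity may be found. The fallback uses known chemistry only and makes the two rings on the lines of Alternative 1. It does not branch from an intermediate, because none of the farnesyl compounds 1–3 can be folded into the daucane core without the enzyme. Of the numbered compounds it sets out from acid 8 only, and it comes back to the route at enone 12.
- The trans-hydrindane trimethylsilyl enol ether F1 (identical with A1; it must be prepared in a separate sequence) is ring-expanded with dichlorocarbene (CHCl3, KOt-Bu) to the 8-chloro enone F2 (identical with A2).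
- Hydrogenation over Pd/C in the presence of Et3N removes the chlorine and saturates C7=C8 to give the C9 ketone F3.
- DDQ cleaves the 4-methoxybenzyl ether to give the 6α-alcohol F4.
- Esterification with 8 under the conditions of step 6 gives the ester F5.
- HF·pyridine removes the tertiary triethylsilyl ether, while acidic fluoride spares the aryl silyl ether, to give the hydroxy ketone F6.
- α-Methylenation at C8 with paraformaldehyde and N-methylanilinium trifluoroacetate gives 12; C8 is the only unhindered α-methylene group, since C10 is neopentyl. Steps 10 and 11 then follow unchanged.

This fallback also removes the need for step 4, at the price of a much longer sequence.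

**Step 4.** What may go wrong: oxidation at the wrong site. Allylic hydroxylation at C7, C10 or C14 and epoxidation of C8=C9 are intrinsically easier than attack on the non-activated C6 methylene, and hydroxylation on the β face of C6 is also possible. The fallback gives up the single engineered, isolated enzyme. It uses preparative whole-cell biotransformation of 4 with wild-type hydroxylating filamentous fungi (strains of Mucor, Cunninghamella, Aspergillus or Beauveria). These oxidise non-activated ring methylenes of sesquiterpene alcohols and supply their own cofactors; the strain is chosen by screening for the 4β,6α-diol. The fallback sets out from 4 and comes back at 5, with no new compound. If no biological oxidant finds C6, the chemical fallback of step 3 covers this step as well, because it carries O6 from the start.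

**Step 8.** What may go wrong: a wrong course of epoxide opening. The possibilities are proton loss from C7 to give the endocyclic allylic alcohol, attack of the aluminium-bound 4β-alkoxide on the activated C8 across the ring, or attack of the amide on the ester. The fallback changes the mechanism from ionic to radical. Cp2TiCl (trivalent titanium, made from Cp2TiCl2 and manganese dust in THF) opens the C8–O bond of 10 homolytically to the tertiary C8 radical. Trapping by a second Cp2TiCl and β-hydride elimination from C14 then give the exocyclic allylic alcohol under neutral conditions that leave the ester and the free alcohol alone. The fallback sets out from 10 and comes back at 11, with no new compound.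

**Step 10.** What may go wrong: hydride addition from the β face, which returns 11, or 1,4-reduction of the α-methylene ketone. The fallback leaves the redox detour and inverts C9 directly. A Mitsunobu reaction of 11 (which is also what a wrong-face reduction returns) with chloroacetic acid, PPh3 and diisopropyl azodicarboxylate gives the 9β-chloroacetate F7 by SN2 displacement from the β face. Thiourea with NaHCO3 then removes the chloroacetyl group in the presence of the aryl ester to give 13. The two approaches are complementary: if hydride prefers the β face of 12, that face is open, and the displacement on 11 from the same side should be easy. The fallback sets out from 11 and comes back at 13.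

## Further compounds

F1 | step 3 | 3-isopropyl-4-(4-methoxybenzyloxy)-7a-methyl-3-(triethylsilyloxy)-6-(trimethylsilyloxy)-2,3,3a,4,7,7a-hexahydro-1H-indene, trans-fused, with C1, C4, C5 and C6 (daucane numbering) configured as in the target | C[Si](C)(C)OC1=C[C@H](OCc3ccc(OC)cc3)[C@@H]2[C@](C)(CC[C@@]2(O[Si](CC)(CC)CC)C(C)C)C1
F2 | step 3 | 8-chloro-6α-(4-methoxybenzyloxy)-4β-(triethylsilyloxy)-14-nordauc-7-en-9-one | ClC1=C[C@H](OCc3ccc(OC)cc3)[C@@H]2[C@](C)(CC[C@@]2(O[Si](CC)(CC)CC)C(C)C)CC1=O
F3 | step 3 | 6α-(4-methoxybenzyloxy)-4β-(triethylsilyloxy)-14-nordaucan-9-one | C1C[C@H](OCc3ccc(OC)cc3)[C@@H]2[C@](C)(CC[C@@]2(O[Si](CC)(CC)CC)C(C)C)CC1=O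
F4 | step 3 | 6α-hydroxy-4β-(triethylsilyloxy)-14-nordaucan-9-one | C1C[C@H](O)[C@@H]2[C@](C)(CC[C@@]2(O[Si](CC)(CC)CC)C(C)C)CC1=O
F5 | step 3 | 9-oxo-4β-(triethylsilyloxy)-14-nordaucan-6α-yl 4-(triisopropylsilyloxy)benzoate | C1C[C@H](OC(=O)c3ccc(O[Si](C(C)C)(C(C)C)C(C)C)cc3)[C@@H]2[C@](C)(CC[C@@]2(O[Si](CC)(CC)CC)C(C)C)CC1=O
F6 | step 3 | 4β-hydroxy-9-oxo-14-nordaucan-6α-yl 4-(triisopropylsilyloxy)benzoate | C1C[C@H](OC(=O)c3ccc(O[Si](C(C)C)(C(C)C)C(C)C)cc3)[C@@H]2[C@](C)(CC[C@@]2(O)C(C)C)CC1=O
F0 | step 4 | none | none
F0 | step 8 | none | none
F7 | step 10 | 9β-(chloroacetoxy)-4β-hydroxydauc-8(14)-en-6α-yl 4-(triisopropylsilyloxy)benzoate | C=C1C[C@H](OC(=O)c3ccc(O[Si](C(C)C)(C(C)C)C(C)C)cc3)[C@@H]2[C@](C)(CC[C@@]2(O)C(C)C)C[C@H]1OC(=O)CCl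
A1 | alternative 1 | 3-isopropyl-4-(4-methoxybenzyloxy)-7a-methyl-3-(triethylsilyloxy)-6-(trimethylsilyloxy)-2,3,3a,4,7,7a-hexahydro-1H-indene, trans-fused, with C1, C4, C5 and C6 (daucane numbering) configured as in the target | C[Si](C)(C)OC1=C[C@H](OCc3ccc(OC)cc3)[C@@H]2[C@](C)(CC[C@@]2(O[Si](CC)(CC)CC)C(C)C)C1
A2 | alternative 1 | 8-chloro-6α-(4-methoxybenzyloxy)-4β-(triethylsilyloxy)-14-nordauc-7-en-9-one | ClC1=C[C@H](OCc3ccc(OC)cc3)[C@@H]2[C@](C)(CC[C@@]2(O[Si](CC)(CC)CC)C(C)C)CC1=O
A3 | alternative 2 | 10-(4-methyl-3-oxopentyl)-1,4-dioxaspiro[4.6]undec-9-en-8-one | O=C1C=C(CCC(=O)C(C)C)CC2(CC1)OCCO2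
A4 | alternative 2 | 9,9-(ethylenedioxy)-4β-hydroxy-14-nordaucan-6-one (trans-fused, 5α-H) | C1CC(=O)[C@@H]2[C@](C)(CC[C@@]2(O)C(C)C)CC13OCCO3
A5 | alternative 3 | 2-diazo-5-[2,5-dimethoxy-4-(methoxymethyl)phenyl]-6-methyl-5-(triethylsilyloxy)heptan-3-one, carbinol carbon configured as C4 of the target | CC(=[N+]=[N-])C(=O)C[C@@](O[Si](CC)(CC)CC)(C(C)C)c1cc(OC)c(COC)cc1OC
A6 | alternative 3 | 6,9,14-trimethoxy-4β-(triethylsilyloxy)dauca-5,7,9-trien-2-one | COCC1=CC(OC)=C2[C@](C)(C(=O)C[C@@]2(O[Si](CC)(CC)CC)C(C)C)C=C1OC
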